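## Structural features

The target is a 2,3,4-trisubstituted oxolane (tetrahydrofuran) lignan with ring atoms O1, C2, C3, C4 and C5. C2 carries a 3,4-dihydroxyphenyl ring, C3 an acetoxymethyl arm and C4 a 4-hydroxy-3-methoxybenzyl group (benzylic carbon C7'). C5 is an unsubstituted OCH2 carbon. The three stereocentres are contiguous, (2S,3R,4R): the C2 aryl group is trans to the C3 arm, and the C3 arm is cis to the C4 benzyl group. The fragile parts are the free catechol (air oxidation), the primary acetate (base-labile, and the only acylated oxygen among four hydroxyls) and the C2–O1 bond. That bond is a benzylic ether activated by a para oxygen, so it is open to acid ionisation and to hydrogenolysis. The real difficulty is the 3,4-cis pair next to a 2,3-trans pair, together with placing one acetyl group on the aliphatic oxygen only. The key step uses two facts: C5 is a lone methylene between O1 and C4, which is the oxidation level of formaldehyde, and C4–C7' can be carried as a styrene double bond. The C4–C5 bond can therefore be made by attack of the styrenyl C4 on an O1=C5 oxocarbenium ion. This closes the oxolane ring and leaves C4 trigonal for a later face-selective hydrogenation.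

## Logic of the disconnections

18 to 17: the C4–H and C7'–H bonds are removed (retro-hydrogenation) and the three phenolic O–H bonds become O–benzyl bonds. C4 is the only stereocentre that an aldol cannot reach, and an exocyclic C4=C7' alkene lets the adjacent C3 arm decide the face. One operation then sets C4 and frees all phenols. The acetate is already present in 17, so the last step exposes no hydroxyl that would need differentiation. The forward step must deliver hydrogen anti to the C3 arm and must spare the benzylic C2–O1 bond.

17 to 14: the C4–C5 bond is cut. This removes the only ring and traces C5 to a one-carbon acetal on the C2 oxygen, leaving an acyclic homoallylic ether with both stereocentres in an open chain. The forward step must ionise the acetal and not the benzylic C2–O bond, must close through C4 (five-membered ring) and not through C7', and must end by clean proton loss. No stereocentre is made, so C2 and C3 have to arrive intact.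

14 to 13 to 12: the O–CH2OMe bond and then the acetyl C–O bond are cut. The C3 arm carries its final acetate from here on and no silyl ether is used, which removes a protection and a deprotection from the end game. The forward steps need primary-selective acetylation of 12 and acetal formation under conditions that do not move the acetyl group.

12 to 11 to 7 plus 8: the primary alcohol is taken back to the imide carbonyl, and the C2–C3 bond (target numbering) is then cut as an aldol. Both stereocentres come from one closed transition state, and the syn aldol corresponds to the 2,3-trans ring. The forward step needs α-selective reaction of a dienolate, auxiliary-controlled facial selectivity, and a reductive cleavage mild enough for the epimerisable α-centre.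

7 to 4 plus 5: the N–acyl bond is cut. This separates the recoverable auxiliary from an achiral acid. The acylation must not shift the styrenyl double bond.

4 to 1 plus 2: the C=C bond is cut as a Wittig olefination. Both partners are catalogue compounds. The alkene geometry should be mainly E, although it is erased later.

## Other disconnections considered

Alternative 1: the cuts are C2–C3 and C4–C7'. In the forward step lithiated dithiane A2 adds to the β-carbon of butenolide A1 anti to the menthyloxy group, and the lactone enolate is benzylated in the same flask with bromide A3 to give the trans,trans lactone A4.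
- In favour: two skeletal bonds and both C3 and C4 are set in one operation under substrate control by a cheap chiral-pool auxiliary. The trans lactone of A4 becomes exactly the required 3,4-cis oxolane once the lactone carbonyl becomes C5 and the acetal carbon becomes the acetoxymethyl carbon.
- Against: C2 arrives masked at the ketone level. Dithiane hydrolysis next to electron-rich arenes, carbonyl reduction and a separate ether closure are still needed, and C2 is set only then. Sulfur residues are unwelcome before a palladium step.
- Comparison: on C4 this plan is the better one, because C4 is fixed by an enolate alkylation of well-established sense and not by a heterogeneous hydrogenation. On structure it is more convergent (three fragments). Mechanistically it avoids a cation near the arenes until the late ring closure, which is an advantage. On step economy it is longer by roughly two to three operations, and C2 control is deferred, where the chosen plan sets C2 and C3 together.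

Alternative 2: the cuts are C2–C3 and the O1–C5 acyl bond. In the forward step aldehyde 8 and the (Z)-allylboronate A5 react through a chair allylboration under a chiral BINOL-derived phosphoric acid, and the borate alkoxide closes onto the ester to give the α-methylene lactone A6.
- In favour: enantiocontrol is catalytic, the closed transition state gives the trans C2/C3 pair directly, and the ring oxygen is installed in the same step.
- Against: the guaiacyl ring is still missing and has to be attached to the exocyclic methylene (Heck-type arylation, then hydrogenation). The lactone carbonyl must then be taken down to CH2 by lactol formation and Lewis-acid silane reduction, which threatens the benzylic C2–O1 bond. A silyl-to-acetate exchange follows. A5 needs several steps, and its selectivity with an electron-rich aldehyde is not assured.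
- Comparison: for C2/C3 the two plans are equal (both use a six-membered closed transition state). This plan is the better one in using a catalyst and no stoichiometric auxiliary. It is the weaker one on step count after the key step and on the carbonyl removal. It depends on the same alkene hydrogenation for C4.

Alternative 3: the cuts are O1–C2 and O1–C5, and before them C2–C3 and C4–C5. The keteniminium ion from amide A7 and allyl ether A8 would give, after hydrolysis, the trans cyclobutanone A9. In the forward key step a buffered peracid inserts oxygen between the carbonyl carbon and the aryl-bearing carbon with retention to give lactone A10.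
- In favour: the ring carbons are assembled very quickly, the migrating group is predictable (the electron-rich secondary benzylic carbon), and the 2,3-trans pair is under thermodynamic control at the epimerisable α-aryl centre.
- Against: the absolute configuration must come from a chiral amine in place of the dimethylamino group of A7 or from a resolution. Electron-rich arenes are exposed to strongly electrophilic amide activation. A10 lacks the C4 benzyl group, and direct enolate benzylation would enter anti to the C4 arm of the lactone, which gives the wrong 3,4-trans pair. A condensation–hydrogenation detour and carbonyl removal are therefore needed.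
- Comparison: regiocontrol of the oxygen insertion is the equal of the regiocontrol of the chosen cyclisation. In ring construction this plan is faster. It is weaker on enantiocontrol, ends in the same reliance on hydrogenation for C4, and is longer overall.

Key step: step 7

## Remarks before the steps

- Assumption: 2 (O-benzylvanillin) and 8 are taken as catalogue compounds, so no phenol protection step is counted.
- Check of the structures: the target is (2S,3R,4R), that is 2,3-trans and 3,4-cis. The syn aldol from the (S)-4-benzyl auxiliary maps onto C2 (S) and C3 (R). The benzylidene in which the aryl group is cis to C5 is Z. No correction of the skeletons was found necessary.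
- Design change: the C3 arm carries its acetate through the cyclisation (14 and 17) in place of a silyl ether. The skeleton and the bond formed in the key step are unchanged.

## Route

Step 1
Reactants: 1 (2-carboxyethyl)triphenylphosphonium bromide; 2 4-(benzyloxy)-3-methoxybenzaldehyde
Product: 4 (E)-4-[4-(benzyloxy)-3-methoxyphenyl]but-3-enoic acid, via ylide carboxylate 3 (not isolated)
Conditions: NaN(SiMe3)2 (2.2 equiv), THF, −78 °C → rt; 1 M HCl; recrystallisation
Reagents that add atoms: none
Why: Wittig olefination; the carboxylate-bearing ylide is expected to give mainly the E-styrene with an aromatic aldehyde, and the minor Z-isomer should be removable by crystallisation (the geometry is in any case erased in steps 7 and 8).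

Step 2
Reactants: 4 (E)-4-[4-(benzyloxy)-3-methoxyphenyl]but-3-enoic acid; 5 (S)-4-benzyl-1,3-oxazolidin-2-one
Product: 7 (S)-4-benzyl-3-{(E)-4-[4-(benzyloxy)-3-methoxyphenyl]but-3-enoyl}-1,3-oxazolidin-2-one, via mixed pivalic anhydride 6 (not isolated)
Conditions: PivCl, Et3N, THF, −20 °C; then 5, LiCl, −20 °C → rt
Reagents that add atoms: none
Why: N-acylation through a mixed pivalic anhydride (LiCl/Et3N protocol); the hindered pivaloyl carbonyl directs the oxazolidinone to the butenoyl carbonyl, and the weak amine base should leave the aryl-conjugated β,γ-double bond in place.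

Step 3
Reactants: 7 (S)-4-benzyl-3-{(E)-4-[4-(benzyloxy)-3-methoxyphenyl]but-3-enoyl}-1,3-oxazolidin-2-one; 8 3,4-bis(benzyloxy)benzaldehyde
Product: 11 (S)-4-benzyl-3-[(2S,3E)-2-{(S)-[3,4-bis(benzyloxy)phenyl](hydroxy)methyl}-4-[4-(benzyloxy)-3-methoxyphenyl]but-3-enoyl]-1,3-oxazolidin-2-one, via boron enolate 9 (not isolated), via boron aldolate 10 (not isolated)
Conditions: n-Bu2BOTf, i-Pr2NEt, CH2Cl2, −78 → 0 °C; 8, −78 → 0 °C; pH 7 buffer, MeOH, 30% H2O2, 0 °C
Reagents that add atoms: none
Why: Evans syn-aldol reaction; the (Z)-boron enolate reacts at its α-carbon through a chair Zimmerman–Traxler transition state on the face away from the benzyl group of the auxiliary, which sets the future C3 and C2 together in the syn relationship that becomes 2,3-trans in the ring. The closed six-membered transition state also enforces α- over γ-attack of the dienolate.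

Step 4
Reactants: 11 (S)-4-benzyl-3-[(2S,3E)-2-{(S)-[3,4-bis(benzyloxy)phenyl](hydroxy)methyl}-4-[4-(benzyloxy)-3-methoxyphenyl]but-3-enoyl]-1,3-oxazolidin-2-one
Product: 12 (1S,2R)-1-[3,4-bis(benzyloxy)phenyl]-2-{(E)-2-[4-(benzyloxy)-3-methoxyphenyl]ethenyl}propane-1,3-diol
Conditions: LiBH4, MeOH (1.1 equiv), THF, 0 °C; aq. NH4Cl
Reagents that add atoms: none
Why: Reductive cleavage of the N-acyl oxazolidinone with lithium borohydride, the β-hydroxyl guiding hydride to the exocyclic carbonyl; no stereocentre is touched, the epimerisable α-position leaves the carbonyl oxidation level at once, and 5 should be recovered.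

Step 5
Reactants: 12 (1S,2R)-1-[3,4-bis(benzyloxy)phenyl]-2-{(E)-2-[4-(benzyloxy)-3-methoxyphenyl]ethenyl}propane-1,3-diol
Product: 13 (2R,3S)-3-[3,4-bis(benzyloxy)phenyl]-2-{(E)-2-[4-(benzyloxy)-3-methoxyphenyl]ethenyl}-3-hydroxypropyl acetate
Conditions: AcCl (1.05 equiv), 2,4,6-collidine, CH2Cl2, −78 °C
Reagents that add atoms: acetyl chloride, CC(Cl)=O
Why: Chemoselective O-acylation; at low temperature with a weak hindered base the primary hydroxyl should react far faster than the hindered secondary benzylic one.

Step 6
Reactants: 13 (2R,3S)-3-[3,4-bis(benzyloxy)phenyl]-2-{(E)-2-[4-(benzyloxy)-3-methoxyphenyl]ethenyl}-3-hydroxypropyl acetate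
Product: 14 (2R,3S)-3-[3,4-bis(benzyloxy)phenyl]-2-{(E)-2-[4-(benzyloxy)-3-methoxyphenyl]ethenyl}-3-(methoxymethoxy)propyl acetate
Conditions: MOMCl, i-Pr2NEt, cat. n-Bu4NI, CH2Cl2, 0 °C → rt
Reagents that add atoms: chloromethyl methyl ether, COCCl
Why: Formation of the mixed formaldehyde acetal by O-alkylation with an α-chloro ether; the amine base is too weak to generate an alkoxide, so acetyl migration from the primary oxygen is not expected.

Step 7
Reactants: 14 (2R,3S)-3-[3,4-bis(benzyloxy)phenyl]-2-{(E)-2-[4-(benzyloxy)-3-methoxyphenyl]ethenyl}-3-(methoxymethoxy)propyl acetate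
Product: 17 {(2S,3R,4Z)-2-[3,4-bis(benzyloxy)phenyl]-4-[4-(benzyloxy)-3-methoxybenzylidene]oxolan-3-yl}methyl acetate, via oxocarbenium ion 15 (not isolated), via benzylic cation 16 (not isolated)
Conditions: Me3SiOTf (1.5 equiv), 2,6-di-tert-butyl-4-methylpyridine (2 equiv), CH2Cl2, −78 → −30 °C; aq. NaHCO3
Reagents that add atoms: none
Why: The silyl triflate silylates the methoxy oxygen of the acetal and methoxytrimethylsilane departs to give the O-methylene oxocarbenium ion 15; the styrene carbon attached to C3 attacks it, forming C4–C5 and the benzylic cation 16, and the hindered pyridine removes the C4 proton to give the aryl-conjugated benzylidene 17. The closest known reaction type is the Prins-type cyclisation of alkoxymethyl oxocarbenium ions onto styrenes, here ended by elimination. The oxolane closes in a 5-exo-trig mode with respect to the alkene and endo with respect to the C=O+ unit. No stereocentre is created: C2 and C3 come from step 3, and the transient C4 centre of 16 disappears on proton loss; the Z geometry is expected because the aryl group turns away from the C3 arm, and it has no bearing on step 8. The step needs closure through C4 and not through C7' (six-membered ring or 2-oxonia-Cope shift), and this should be secured by the cation developing at the benzylic carbon, stabilised by the para-benzyloxy group, only when C4 is the attacking atom. It also needs acetal ionisation ahead of ionisation of the electron-rich benzylic C2–O bond, for which the low temperature and the more accessible methoxy oxygen are relied on; cleavage of the acetal in the opposite sense is reversible and should drain into the irreversible cyclisation. The pyridine base takes up triflic acid, so the styrene, the 2-aryl ether and the acetate are kept from protic acid, and rapid proton loss is favoured over Friedel–Crafts capture of 16 by the catechol ring.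

Step 8
Reactants: 17 {(2S,3R,4Z)-2-[3,4-bis(benzyloxy)phenyl]-4-[4-(benzyloxy)-3-methoxybenzylidene]oxolan-3-yl}methyl acetate
Product: 18 {(2S,3R,4R)-2-(3,4-dihydroxyphenyl)-4-(4-hydroxy-3-methoxybenzyl)oxolan-3-yl}methyl acetate (target)
Conditions: H2 (1 atm), 10% Pd/C, EtOAc–EtOH, rt; filtration under argon
Reagents that add atoms: none
Why: Heterogeneous catalytic hydrogenation with hydrogenolysis of the three aryl benzyl ethers in the same operation; hydrogen should reach the exocyclic alkene from the ring face opposite the adjacent C3 acetoxymethyl arm, so the new benzyl group ends cis to that arm (4R). Neutral solvent, ambient pressure and prompt termination should spare the benzylic C2–O1 bond, and the acetate stays as the only acylated oxygen.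

## Compound list

1 | (2-carboxyethyl)triphenylphosphonium bromide | OC(=O)CC[P+](c1ccccc1)(c1ccccc1)c1ccccc1.[Br-] | starting material
2 | 4-(benzyloxy)-3-methoxybenzaldehyde | COc1cc(C=O)ccc1OCc1ccccc1 | starting material
3 | sodium 3-(triphenyl-λ5-phosphanylidene)propanoate (ylide carboxylate) | [Na+].[O-]C(=O)CC=P(c1ccccc1)(c1ccccc1)c1ccccc1 | intermediate (not isolated)
4 | (E)-4-[4-(benzyloxy)-3-methoxyphenyl]but-3-enoic acid | OC(=O)C/C=C/c1ccc(OCc2ccccc2)c(OC)c1 | intermediate
5 | (S)-4-benzyl-1,3-oxazolidin-2-one | O=C1N[C@@H](Cc2ccccc2)CO1 | starting material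
6 | (E)-4-[4-(benzyloxy)-3-methoxyphenyl]but-3-enoic pivalic anhydride | CC(C)(C)C(=O)OC(=O)C/C=C/c1ccc(OCc2ccccc2)c(OC)c1 | intermediate (not isolated)
7 | (S)-4-benzyl-3-{(E)-4-[4-(benzyloxy)-3-methoxyphenyl]but-3-enoyl}-1,3-oxazolidin-2-one | O=C(C/C=C/c1ccc(OCc2ccccc2)c(OC)c1)N1[C@@H](Cc2ccccc2)COC1=O | intermediate
8 | 3,4-bis(benzyloxy)benzaldehyde | O=Cc1ccc(OCc2ccccc2)c(OCc2ccccc2)c1 | starting material
9 | dibutylboron (Z)-enolate of 7 (1Z,3E-dienyl borinate) | CCCCB(CCCC)O/C(=C\C=C\c1ccc(OCc2ccccc2)c(OC)c1)N1[C@@H](Cc2ccccc2)COC1=O | intermediate (not isolated)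
10 | O-dibutylboryl aldolate of 11 | CCCCB(CCCC)O[C@H](c1ccc(OCc2ccccc2)c(OCc2ccccc2)c1)[C@@H](C(=O)N1[C@@H](Cc2ccccc2)COC1=O)/C=C/c1ccc(OCc2ccccc2)c(OC)c1 | intermediate (not isolated)
11 | (S)-4-benzyl-3-[(2S,3E)-2-{(S)-[3,4-bis(benzyloxy)phenyl](hydroxy)methyl}-4-[4-(benzyloxy)-3-methoxyphenyl]but-3-enoyl]-1,3-oxazolidin-2-one | O[C@H](c1ccc(OCc2ccccc2)c(OCc2ccccc2)c1)[C@@H](C(=O)N1[C@@H](Cc2ccccc2)COC1=O)/C=C/c1ccc(OCc2ccccc2)c(OC)c1 | intermediate
12 | (1S,2R)-1-[3,4-bis(benzyloxy)phenyl]-2-{(E)-2-[4-(benzyloxy)-3-methoxyphenyl]ethenyl}propane-1,3-diol | O[C@H](c1ccc(OCc2ccccc2)c(OCc2ccccc2)c1)[C@@H](CO)/C=C/c1ccc(OCc2ccccc2)c(OC)c1 | intermediate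
13 | (2R,3S)-3-[3,4-bis(benzyloxy)phenyl]-2-{(E)-2-[4-(benzyloxy)-3-methoxyphenyl]ethenyl}-3-hydroxypropyl acetate | O[C@H](c1ccc(OCc2ccccc2)c(OCc2ccccc2)c1)[C@@H](COC(C)=O)/C=C/c1ccc(OCc2ccccc2)c(OC)c1 | intermediate
14 | (2R,3S)-3-[3,4-bis(benzyloxy)phenyl]-2-{(E)-2-[4-(benzyloxy)-3-methoxyphenyl]ethenyl}-3-(methoxymethoxy)propyl acetate | COCO[C@H](c1ccc(OCc2ccccc2)c(OCc2ccccc2)c1)[C@@H](COC(C)=O)/C=C/c1ccc(OCc2ccccc2)c(OC)c1 | intermediate
15 | O-methylene oxocarbenium triflate derived from 14 | C=[O+][C@H](c1ccc(OCc2ccccc2)c(OCc2ccccc2)c1)[C@@H](COC(C)=O)/C=C/c1ccc(OCc2ccccc2)c(OC)c1.[O-]S(=O)(=O)C(F)(F)F | intermediate (not isolated)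
16 | (2S,3R)-oxolanyl benzylic cation triflate (C4 configuration undefined) | COc1cc([CH+]C2CO[C@H](c3ccc(OCc4ccccc4)c(OCc4ccccc4)c3)[C@H]2COC(C)=O)ccc1OCc1ccccc1.[O-]S(=O)(=O)C(F)(F)F | intermediate (not isolated)
17 | {(2S,3R,4Z)-2-[3,4-bis(benzyloxy)phenyl]-4-[4-(benzyloxy)-3-methoxybenzylidene]oxolan-3-yl}methyl acetate | COc1cc(/C=C2\CO[C@H](c3ccc(OCc4ccccc4)c(OCc4ccccc4)c3)[C@H]2COC(C)=O)ccc1OCc1ccccc1 | intermediate
18 | {(2S,3R,4R)-2-(3,4-dihydroxyphenyl)-4-(4-hydroxy-3-methoxybenzyl)oxolan-3-yl}methyl acetate | COc1cc(C[C@H]2CO[C@H](c3ccc(O)c(O)c3)[C@H]2COC(C)=O)ccc1O | target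

## Step count and least certain steps

Total step count: 8. Longest linear sequence: 8 steps (from 1 and 2 to 18).

**Step 7 (key step).** Several things may go wrong.
- The benzylic C2–O bond may ionise in competition with the acetal, with loss of the acetal oxygen or epimerisation.
- The benzylic cation may be captured by the electron-rich catechol ring or by methoxide before proton loss.
- A 2-oxonia-Cope shift may scramble the chain.
- The ester carbonyl may tie up the silyl triflate or take part in cation capture.

The fallback removes the Lewis-basic ester from the cyclisation and restores the non-coordinating silyl ether substrate. It sets out from 12. Selective silylation of the primary hydroxyl (t-BuPh2SiCl, imidazole, CH2Cl2) should give (1S,2R,3E)-1-[3,4-bis(benzyloxy)phenyl]-4-[4-(benzyloxy)-3-methoxyphenyl]-2-{[(tert-butyldiphenylsilyl)oxy]methyl}but-3-en-1-ol F1. Acetal formation as in step 6 should give its methoxymethyl ether F2. Cyclisation under the conditions of step 7 (or with SnCl4) should give tert-butyl({(2S,3R,4Z)-2-[3,4-bis(benzyloxy)phenyl]-4-[4-(benzyloxy)-3-methoxybenzylidene]oxolan-3-yl}methoxy)diphenylsilane F3. Desilylation with n-Bu4NF in THF should give {(2S,3R,4Z)-2-[3,4-bis(benzyloxy)phenyl]-4-[4-(benzyloxy)-3-methoxybenzylidene]oxolan-3-yl}methanol F4. Acetylation (Ac2O, pyridine) comes back to the route at 17.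

**Step 8.** Facial selectivity may be poor, because the C2 aryl group lies on the ring face opposite the C3 arm and may partly offset its shielding. Over-reduction may also occur, by hydrogenolysis of the benzylic C2–O1 bond (ring opening) or of the allylic C5–O1 bond before the alkene is saturated.

The fallback separates alkene reduction from deprotection and sets out from 17. The alkene is reduced by metal-hydride hydrogen-atom transfer (Mn(dpm)3, trivalent manganese, PhSiH3, t-BuOOH, i-PrOH). A bulky manganese hydride should deliver the hydrogen atom to C4 from the less hindered face, and neither benzyl ethers nor the ring C–O bonds are touched. This should give {(2S,3R,4R)-2-[3,4-bis(benzyloxy)phenyl]-4-[4-(benzyloxy)-3-methoxybenzyl]oxolan-3-yl}methyl acetate F5, at which stage any C4 epimer can be removed by chromatography. Transfer hydrogenolysis (Pd/C, cyclohexa-1,4-diene, EtOH), with no alkene left to compete, comes back at 18.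

**Step 3.** The dienolate may react at its γ-carbon or equilibrate, and the electron-rich aldehyde may react sluggishly. The doubly activated α-centre of the adduct may epimerise, or the adduct may undergo retro-aldol cleavage during work-up.

The fallback installs the aryl group after the aldol and sets out from 5 and 8. Compound 5 is N-acylated with but-3-enoic acid under the conditions of step 2 to give (S)-4-benzyl-3-(but-3-enoyl)-1,3-oxazolidin-2-one F6. The boron aldol with 8 under the conditions of step 3 should give (S)-4-benzyl-3-[(2S)-2-{(S)-[3,4-bis(benzyloxy)phenyl](hydroxy)methyl}but-3-enoyl]-1,3-oxazolidin-2-one F7. Reduction with LiBH4 should give (1S,2R)-1-[3,4-bis(benzyloxy)phenyl]-2-ethenylpropane-1,3-diol F8. Cross-metathesis of F8 with 1-(benzyloxy)-4-ethenyl-2-methoxybenzene F9 (from 2 by methylenation with Ph3P=CH2), using the second-generation Grubbs catalyst in CH2Cl2 at 40 °C, comes back at 12.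

**Step 5.** Acetylation may run on to the secondary benzylic hydroxyl, or the acetyl group may migrate during handling, which would blur the distinction between the two oxygens.

The fallback changes the order of operations so that no selectivity is needed, and sets out from 11. The secondary hydroxyl is converted first (MOMCl, i-Pr2NEt) into (S)-4-benzyl-3-[(2S,3E)-2-{(S)-[3,4-bis(benzyloxy)phenyl](methoxymethoxy)methyl}-4-[4-(benzyloxy)-3-methoxyphenyl]but-3-enoyl]-1,3-oxazolidin-2-one F10. Reduction with LiBH4 should give (2R,3S)-3-[3,4-bis(benzyloxy)phenyl]-2-{(E)-2-[4-(benzyloxy)-3-methoxyphenyl]ethenyl}-3-(methoxymethoxy)propan-1-ol F11. Its single hydroxyl is acetylated (Ac2O, pyridine, cat. DMAP), and the sequence comes back at 14.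

## Further compounds

F1 | step 7 | (1S,2R,3E)-1-[3,4-bis(benzyloxy)phenyl]-4-[4-(benzyloxy)-3-methoxyphenyl]-2-{[(tert-butyldiphenylsilyl)oxy]methyl}but-3-en-1-ol | O[C@H](c1ccc(OCc2ccccc2)c(OCc2ccccc2)c1)[C@@H](CO[Si](c1ccccc1)(c1ccccc1)C(C)(C)C)/C=C/c1ccc(OCc2ccccc2)c(OC)c1
F2 | step 7 | methoxymethyl ether of F1 | COCO[C@H](c1ccc(OCc2ccccc2)c(OCc2ccccc2)c1)[C@@H](CO[Si](c1ccccc1)(c1ccccc1)C(C)(C)C)/C=C/c1ccc(OCc2ccccc2)c(OC)c1
F3 | step 7 | tert-butyl({(2S,3R,4Z)-2-[3,4-bis(benzyloxy)phenyl]-4-[4-(benzyloxy)-3-methoxybenzylidene]oxolan-3-yl}methoxy)diphenylsilane | COc1cc(/C=C2\CO[C@H](c3ccc(OCc4ccccc4)c(OCc4ccccc4)c3)[C@H]2CO[Si](c3ccccc3)(c3ccccc3)C(C)(C)C)ccc1OCc1ccccc1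
F4 | step 7 | {(2S,3R,4Z)-2-[3,4-bis(benzyloxy)phenyl]-4-[4-(benzyloxy)-3-methoxybenzylidene]oxolan-3-yl}methanol | COc1cc(/C=C2\CO[C@H](c3ccc(OCc4ccccc4)c(OCc4ccccc4)c3)[C@H]2CO)ccc1OCc1ccccc1
F5 | step 8 | {(2S,3R,4R)-2-[3,4-bis(benzyloxy)phenyl]-4-[4-(benzyloxy)-3-methoxybenzyl]oxolan-3-yl}methyl acetate | COc1cc(C[C@H]2CO[C@H](c3ccc(OCc4ccccc4)c(OCc4ccccc4)c3)[C@H]2COC(C)=O)ccc1OCc1ccccc1
F6 | step 3 | (S)-4-benzyl-3-(but-3-enoyl)-1,3-oxazolidin-2-one | C=CCC(=O)N1[C@@H](Cc2ccccc2)COC1=O
F7 | step 3 | (S)-4-benzyl-3-[(2S)-2-{(S)-[3,4-bis(benzyloxy)phenyl](hydroxy)methyl}but-3-enoyl]-1,3-oxazolidin-2-one | O[C@H](c1ccc(OCc2ccccc2)c(OCc2ccccc2)c1)[C@@H](C(=O)N1[C@@H](Cc2ccccc2)COC1=O)C=C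
F8 | step 3 | (1S,2R)-1-[3,4-bis(benzyloxy)phenyl]-2-ethenylpropane-1,3-diol | O[C@H](c1ccc(OCc2ccccc2)c(OCc2ccccc2)c1)[C@@H](CO)C=C
F9 | step 3 | 1-(benzyloxy)-4-ethenyl-2-methoxybenzene | C=Cc1ccc(OCc2ccccc2)c(OC)c1
F10 | step 5 | (S)-4-benzyl-3-[(2S,3E)-2-{(S)-[3,4-bis(benzyloxy)phenyl](methoxymethoxy)methyl}-4-[4-(benzyloxy)-3-methoxyphenyl]but-3-enoyl]-1,3-oxazolidin-2-one | COCO[C@H](c1ccc(OCc2ccccc2)c(OCc2ccccc2)c1)[C@@H](C(=O)N1[C@@H](Cc2ccccc2)COC1=O)/C=C/c1ccc(OCc2ccccc2)c(OC)c1
F11 | step 5 | (2R,3S)-3-[3,4-bis(benzyloxy)phenyl]-2-{(E)-2-[4-(benzyloxy)-3-methoxyphenyl]ethenyl}-3-(methoxymethoxy)propan-1-ol | COCO[C@H](c1ccc(OCc2ccccc2)c(OCc2ccccc2)c1)[C@@H](CO)/C=C/c1ccc(OCc2ccccc2)c(OC)c1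
A1 | alternative 1 | (5R)-5-{[(1R,2S,5R)-5-methyl-2-(propan-2-yl)cyclohexyl]oxy}furan-2(5H)-one | C[C@@H]1CC[C@H]([C@@H](C1)O[C@@H]2OC(=O)C=C2)C(C)C
A2 | alternative 1 | 2-[3,4-bis(benzyloxy)phenyl]-1,3-dithiane | C1CSC(SC1)c1ccc(OCc2ccccc2)c(OCc2ccccc2)c1
A3 | alternative 1 | 1-(benzyloxy)-4-(bromomethyl)-2-methoxybenzene | COc1cc(CBr)ccc1OCc1ccccc1
A4 | alternative 1 | (3R,4R,5R)-3-[4-(benzyloxy)-3-methoxybenzyl]-4-{2-[3,4-bis(benzyloxy)phenyl]-1,3-dithian-2-yl}-5-{[(1R,2S,5R)-5-methyl-2-(propan-2-yl)cyclohexyl]oxy}oxolan-2-one | C[C@@H]1CC[C@H]([C@@H](C1)O[C@@H]2OC(=O)[C@H](Cc3ccc(OCc4ccccc4)c(OC)c3)[C@H]2C5(c6ccc(OCc7ccccc7)c(OCc7ccccc7)c6)SCCCS5)C(C)C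
A5 | alternative 2 | ethyl (2Z)-4-[(tert-butyldimethylsilyl)oxy]-2-[(4,4,5,5-tetramethyl-1,3,2-dioxaborolan-2-yl)methyl]but-2-enoate | CCOC(=O)/C(CB1OC(C)(C)C(C)(C)O1)=C\CO[Si](C)(C)C(C)(C)C
A6 | alternative 2 | (4R,5S)-5-[3,4-bis(benzyloxy)phenyl]-4-{[(tert-butyldimethylsilyl)oxy]methyl}-3-methylideneoxolan-2-one | O=C1O[C@H](c2ccc(OCc3ccccc3)c(OCc3ccccc3)c2)[C@@H](CO[Si](C)(C)C(C)(C)C)C1=C
A7 | alternative 3 | 2-[3,4-bis(benzyloxy)phenyl]-N,N-dimethylacetamide | CN(C)C(=O)Cc1ccc(OCc2ccccc2)c(OCc2ccccc2)c1
A8 | alternative 3 | triisopropyl(prop-2-en-1-yloxy)silane | C=CCO[Si](C(C)C)(C(C)C)C(C)C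
A9 | alternative 3 | (2S,3S)-2-[3,4-bis(benzyloxy)phenyl]-3-{[(triisopropylsilyl)oxy]methyl}cyclobutan-1-one | O=C1[C@H](c2ccc(OCc3ccccc3)c(OCc3ccccc3)c2)[C@@H](CO[Si](C(C)C)(C(C)C)C(C)C)C1
A10 | alternative 3 | (4R,5S)-5-[3,4-bis(benzyloxy)phenyl]-4-{[(triisopropylsilyl)oxy]methyl}oxolan-2-one | O=C1O[C@H](c2ccc(OCc3ccccc3)c(OCc3ccccc3)c2)[C@@H](CO[Si](C(C)C)(C(C)C)C(C)C)C1
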